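(The earlier runs and the new flask were generated by integration for substances that don't exist, noise included.)

The autumn run makes target steadily, 13.2% by 90.0 s, on 4.8 mM of nucleophile; the new flask charges 2.40 mM.

| flask | solid electrophile | nucleophile | buffer base | buffer acid | remark | time |
|---|---|---|---|---|---|---|
| autumn | 2 mM | 4.8 mM | 6 mM | 2 mM | run made earlier |  |
| flask | 2.0 mM | 2.40 mM | 6.00 mM | 2.00 mM |  | 15 min |

autumn run (percent of the solid electrophile charged)

| time / s | solid electrophile / % | target / % |
|---|---|---|
| 15.0 | 93.1 | 0.6 |
| 30.0 | 87.2 | 3.1 |
| 50.0 | 79.3 | 5.1 |
| 60.0 | 75.9 | 6.9 |
| 80.0 | 68.0 | 11.2 |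
| 90.0 | 65.4 | 13.2 |

(scatter of a reading: 0.5 percentage points)

- acid is the free proton; pH is minus the decimal logarithm of its molar concentration
- percent here means solid electrophile units held: one side product counts as two
- solid electrophile is a solid; its amount is given per volume of the solution
- what may be going on: electrophile + nucleophile -> acid + target + leaving group; protonated nucleophile <-> nucleophile + acid; buffer acid <-> buffer base + acid; solid electrophile <-> electrophile; electrophile + target -> side product
- at the start none of the solid electrophile is in solution
- what has only dissolved of solid electrophile counts as not reacted
- the earlier runs do not show the pH; that part of a forecast is a guess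

* part of the solid electrophile that has reacted (what has only dissolved counts as not reacted) at 15 min
* pH of the solution at 15 min

1. The bench rule counts equivalents. The new flask holds 1.20 nucleophile per solid electrophile, an excess. The autumn solid readings give a half-life of 2.45 min, shorter than 15 min, so the rule promises full reaction.

2. The rule stops at a ratio: buffer acid to nucleophile is 0.833 in this flask, against 0.417 in autumn. I guess the nucleophile is the stronger base, which the runs don't show. Then each buffer acid holds one nucleophile as protonated nucleophile.

3. Each coupling of electrophile with nucleophile also releases acid, which holds a second nucleophile. But a target that goes on to side product counts two units, so the two factors cancel.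

4. The spare share is 20.0%: nucleophile charge minus buffer acid charge, per solid electrophile charged. It is a small difference of two large charges, and it makes the nucleophile the limiting reagent. I commit to about 20.0% reacted.

5. The forecast says 73% and pH 7, working from “second-order kinetics after a lag”. My number differs from its 73%; I have no better pH.

6. The flask gives 27.3% reacted and pH 6.97.

    electrophile + nucleophile → acid + target + leaving group (k = 5.22 M⁻¹ s⁻¹)
    protonated nucleophile ⇌ nucleophile + acid, settled at all times (K = 6.30 × 10⁻¹⁰ M)
    buffer acid ⇌ buffer base + acid, settled at all times (K = 5.00 × 10⁻⁶ M)
    solid electrophile ⇌ electrophile, rate k4*(cs4 - [electrophile]) while solid is left; crystals form when [electrophile] > cs4 (solubility = 1.40 mM, k = 0.00659 s⁻¹)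
    electrophile + target → side product (k = 8.44 M⁻¹ s⁻¹)

The constants stand 5.0 × 10⁻⁶ M for buffer acid against 6.3 × 10⁻¹⁰ M for protonated nucleophile, as I guessed. The spare share of 20.0% lies 7.3 percentage points under the flask's answer. The spare share needs a correction: 8.40% of the buffer acid charge still stands at 15.0 min, which adds 8.40% and makes 28.4%. The neighbour flask with 1.2 mM of buffer acid has a spare share of 60.0%; its remaining 7.79% of buffer acid adds 4.68%, making 64.7%, and that flask gives 63.0%.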